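## Structural features

Ferocaulidin is the 7-O-ether of umbelliferone with a bicyclic sesquiterpene alcohol. Drimane-type numbering is used throughout: decalin carbons C1–C10, C11 = OCH2 on C9, C12 = CH3 on C8, two CH3 on C4, one CH3 on C10; ring A is C1–C5/C10 and ring B is C5–C10. Ring A is a cyclohexane with a gem-dimethyl group at C4 and an axial hydroxyl at C3 (cis to H-5, trans to the C10 methyl). Ring B is a cyclohexenone (C6=O, C7=C8, CH3 on C8), trans-fused to ring A through C5–C10. C5 (H), C10 (quaternary, CH3) and C9 (CH2OAr, cis to the C10 methyl) are contiguous, and C3 is remote from them. The absolute configuration (3S,5S,9R,10S) is the mirror image, at C5/C9/C10, of the drimanes available from sclareolide-type chiral-pool material. Fragile points: C5–H is α to the ketone and can epimerise; C9–H is γ to the enone with the aryloxy group in the vinylogous β-position, so base can expel umbelliferone; the coumarin lactone tolerates neither hydride nor hydroxide. The real difficulty is the quaternary stereocentre C10, in the correct absolute sense, flanked by two further stereocentres in a ring that is oxidised at C6, unsaturated at C7=C8 and methylated at C8, together with the axial C3 alcohol, which a chair-like cyclisation onto an epoxide cannot deliver. The key step exploits the fact that ring B with its substituents (C6=O, C7=C8–CH3, C10–CH3, and an oxidised C9 para to C6) is, atom for atom, 2,6-dimethyl-1,4-benzoquinone, and that C1–C4 with the two methyls on C4 is 4-methylpenta-1,3-diene. A [4+2] cycloaddition across C5=C10 of the quinone (new bonds C1–C10 and C4–C5) therefore assembles fourteen of the fifteen terpenoid carbons, ring A, the angular methyl, both ring-fusion centres and the whole oxidation pattern of ring B in one step.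

## Logic of the disconnections

13 to 12: no C–C bond is cut; the C6 carbonyl of 13 is traced to the allylic alcohol of 12. As long as C6 is sp3, C5 cannot epimerise and C9–H is not acidic, so the base-sensitive combination of enone and aryloxymethyl group exists only after the last, neutral step. The forward step needs an oxidant that takes the allylic C6–OH and leaves the saturated C3–OH.

12 to 10 and 11: the C11–O aryl ether bond is cut. Nine carbons and the lactone then come from a commercial phenol, and the ether is made before the enone exists. The forward step must select the primary hydroxyl of 10 over two hindered secondary ones and must not use base.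

10 to 8 (through 9): the C11–O and C9–H bonds are cut together, as an anti-Markovnikov hydration of an exocyclic C9=C11 double bond. C9 is thereby removed as a stereocentre and is set last among the ring-B centres, by reagent approach anti to the neighbouring axial methyl on C10. The forward step needs site selectivity for the 1,1-disubstituted terminus of the diene over C7=C8, and that facial selectivity.

8 to 7: the C2–H bond is cut, as a hydride opening of a 2,3-epoxide. Trans-diaxial opening of an epoxide whose oxygen lies anti to the angular methyl is a reliable source of an axial C3–OH next to the gem-dimethyl group and avoids an oxidation/reduction inversion. The forward step needs attack at C2, not at the neopentylic C3, and a substrate free of carbonyl groups.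

7 to 6: the C9=C11 double bond is cut, as a carbonyl methylenation. This removes the only carbon that does not come from the two cycloaddition partners and reveals the C9 ketone. The forward step must olefinate a ketone flanked by a quaternary carbon and a methyl-bearing sp2 carbon in the presence of a free hydroxyl and an epoxide.

6 to 5: the C6–H bond is cut, as a 1,2-reduction. The two carbonyls inherited from the quinone must be told apart, and the less hindered C6 carbonyl is parked as an alcohol while C9 is olefinated. The forward step needs site selectivity for C6 over C9 and 1,2- over 1,4-reduction.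

5 to 4: the two C–O bonds of the epoxide are cut. At this stage C2=C3 is the only electron-rich olefin, so no protecting group is needed. The forward step must deliver oxygen anti to the angular methyl.

4 to 3: the C5–H bond is cut, as an epimerisation α to the C6 ketone. The trans ring fusion is left to a late, separate operation so that the cycloaddition need only control C10. The forward step needs the trans isomer to be the more stable one or to be formed under kinetic protonation.

3 to 1 and 2: the bonds C1–C10 and C4–C5 are cut, as a retro-[4+2]. This is the largest simplification of the route: a bicyclic ene-dione with a quaternary stereocentre falls apart into two achiral commercial compounds. The forward step must control the absolute configuration at C10 and the regiochemistry (CH2 terminus of 2 to the methyl-bearing carbon of 1), and must cope with the cis-methyl group of 2.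

## Other disconnections considered

Alternative 1: cut C4–C5 and C9–C10 and trace the C3 oxygen to an epoxide. The forward key step is the Lewis-acid bicyclisation of (2E,6E,10R)-10,11-epoxyfarnesyl acetate A1 (or of its umbelliferone ether) to the hydroxy acetate A2. This is the biomimetic route that comes to mind first. Grounds for preferring the chosen plan:
- In the chair–chair transition state the C3–O bond is antiperiplanar to the forming C4–C5 bond and ends equatorial, so A2 has the wrong C3 configuration and would need oxidation and hindered-hydride reduction.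
- The terminating proton loss can give C7=C8, C8=C12 and C8=C9 isomers.
- Ring B arrives without oxygen at C6, so a late allylic oxidation would have to distinguish C6 from C9 and C12.
- The enantiopure epoxide itself costs about three steps.

Alternative 2: cut C1–C10 and C4–C5 in the Michael/aldol sense. The forward key step is the D-proline-catalysed Robinson annulation of triketone A3 to the (R)-Wieland–Miescher ketone A4. The same two bonds are made as in the chosen plan, and the quaternary centre is set reliably. However, A4 carries only the angular methyl: the gem-dimethyl group, the C6 oxygen, the C7=C8 bond, the C8 methyl and C11 must each be added in separate operations (dimethylation with olefin migration, oxidation-level changes at C6, C8 methylation, C9 homologation). A conservative count exceeds fifteen steps, against nine when the quinone brings these groups with it.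

Alternative 3: cut C5–C10 and C8–C9. The forward key step is an intramolecular Diels–Alder reaction of the acyclic silyloxy-triene A5 to the bicyclic silyl enol ether A6. It would close both rings at once and relay C3 to C5, C9 and C10, and the enol ether would be oxidised to the enone afterwards. Grounds for preferring the chosen plan:
- The correct relay requires the C3 silyloxy group to sit axial in the chair-like tether, against its preference, so facial control is insecure.
- The C5–C10 bond would have to form between a diene terminus bearing a tertiary alkyl group and the β,β-disubstituted carbon of an enoate.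
- A5 itself needs roughly eight steps.

Key step: step 1

Assumption 1: the (S)-configured oxazaborolidinium catalyst is taken to shield the face of the complexed quinone that leads to 3; if the sense of induction is the reverse, the (R)-catalyst, equally available, is used with no other change.
Assumption 2: the C6 carbinol configuration drawn for 6–12 (hydroxyl cis to the C10 methyl) is the expected one and is immaterial, because C6 is re-oxidised in step 9.

## Steps

Step 1
Reactants: 1 2,6-dimethyl-1,4-benzoquinone; 2 4-methylpenta-1,3-diene
Product: 3 (4aS,8aR)-2,5,5,8a-tetramethyl-4a,5,8,8a-tetrahydronaphthalene-1,4-dione (cis-fused; C10 methyl and H-5 cis)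
Conditions: (S)-1-(2-methylphenyl)-3,3-diphenyltetrahydro-1H,3H-pyrrolo[1,2-c][1,3,2]oxazaborole (20 mol%), HNTf2 (18 mol%), 2 (3 equiv), CH2Cl2, −78 to −40 °C
Reagents that add atoms: none
Why: Lewis-acid-catalysed Diels–Alder reaction in which the chiral oxazaborolidinium ion binds the lone pair of the more basic, unhindered C6 carbonyl of 1 (the one flanked by two vinylic C–H bonds), lowering the LUMO of the adjacent C5=C10 bond and shielding one of its faces with the catalyst aryl group. The closest known reaction type is the oxazaborolidinium-catalysed enantioselective cycloaddition of methyl-substituted 1,4-benzoquinones with acyclic 1,3-dienes, which gives cis-fused ene-diones with an angular methyl group. Ring A (C1–C5, C10) is closed in one asynchronous, suprafacial [4+2] event that forms C1–C10 and C4–C5. C10 is set by the catalyst-controlled face of attack; C5 follows by cis addition and is corrected in step 2. Regioselectivity is needed and is secured twice over: in the complexed enone C10 is the β-carbon, and 2 is most nucleophilic at its CH2 terminus because the dimethylated terminus best carries the developing positive charge, so CH2 bonds to C10 and CMe2 to C5, while the opposite orientation would create two adjacent quaternary carbons. The two ring olefins of 1 are homotopic, so no site selectivity is required, and a second addition is disfavoured because the remaining C7=C8 bond adjoins the hindered C9 carbonyl. The cis-methyl group of 2 twists the s-cis conformer and slows the reaction, which is why a cationic, strongly Lewis-acidic catalyst and an excess of the volatile diene are used.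

Step 2
Reactants: 3 (4aS,8aR)-2,5,5,8a-tetramethyl-4a,5,8,8a-tetrahydronaphthalene-1,4-dione
Product: 4 (4aR,8aR)-2,5,5,8a-tetramethyl-4a,5,8,8a-tetrahydronaphthalene-1,4-dione (trans-fused)
Conditions: DBU (0.2 equiv), toluene, 23 °C, argon
Reagents that add atoms: none
Why: Base-mediated epimerisation through the C5=C6 enolate, C5 being the only enolisable α-position of the ene-dione (C10 is quaternary); the trans-fused isomer is expected to be the more stable one, as in other 6-oxo-4,4,10-trimethyldecalins, and reprotonation anti to the angular methyl also leads to it, while C10 is untouched.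

Step 3
Reactants: 4 (4aR,8aR)-2,5,5,8a-tetramethyl-4a,5,8,8a-tetrahydronaphthalene-1,4-dione
Product: 5 (4aR,6R,7S,8aR)-6,7-epoxy-2,5,5,8a-tetramethyl-4a,5,6,7,8,8a-hexahydronaphthalene-1,4-dione (epoxide oxygen anti to the angular methyl; drimane positions C2/C3)
Conditions: mCPBA, NaHCO3, CH2Cl2, 0 °C
Reagents that add atoms: mCPBA (3-chloroperoxybenzoic acid), OOC(=O)c1cccc(Cl)c1
Why: Peracid (Prilezhaev) epoxidation; C2=C3 is the only nucleophilic olefin because C7=C8 belongs to the electron-poor ene-dione, and the peracid approaches anti to the axial C10 methyl and the pseudo-axial C4 methyl, so the oxygen is placed on the face of H-5 and already gives C3 the configuration of the target.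

Step 4
Reactants: 5 (4aR,6R,7S,8aR)-6,7-epoxy-2,5,5,8a-tetramethyl-4a,5,6,7,8,8a-hexahydronaphthalene-1,4-dione
Product: 6 (4S,4aR,6R,7S,8aR)-6,7-epoxy-4-hydroxy-2,5,5,8a-tetramethyl-4a,5,6,7,8,8a-hexahydronaphthalen-1(4H)-one (C6 alcohol, C9 ketone in drimane numbering)
Conditions: NaBH4 (1.0 equiv), CeCl3·7H2O, MeOH, −78 °C
Reagents that add atoms: none
Why: Luche 1,2-reduction; the C6 carbonyl (flanked by CH and vinylic CH) should react ahead of the C9 carbonyl (flanked by quaternary C10 and the methyl-bearing C8), with hydride entering C6 anti to the two syn-axial methyl groups to give the axial alcohol; from here on C5 is no longer α to a carbonyl and is locked.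

Step 5
Reactants: 6 (4S,4aR,6R,7S,8aR)-6,7-epoxy-4-hydroxy-2,5,5,8a-tetramethyl-4a,5,6,7,8,8a-hexahydronaphthalen-1(4H)-one
Product: 7 (1S,4aR,6S,7R,8aS)-6,7-epoxy-3,4a,8,8-tetramethyl-4-methylidene-1,4,4a,5,6,7,8,8a-octahydronaphthalen-1-ol
Conditions: Ph3PCH3Br, KN(SiMe3)2 (4 equiv of ylide), THF, 0 to 65 °C
Reagents that add atoms: methyltriphenylphosphonium bromide, C[P+](c1ccccc1)(c1ccccc1)c1ccccc1.[Br-]
Why: Wittig methylenation of the remaining C9 ketone supplies the fifteenth carbon (C11); the non-stabilised ylide adds 1,2 to the hindered enone, the C6 hydroxyl is carried as its alkoxide (which disfavours γ-deprotonation), and the hindered disubstituted epoxide should not be attacked; no stereocentre is formed.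

Step 6
Reactants: 7 (1S,4aR,6S,7R,8aS)-6,7-epoxy-3,4a,8,8-tetramethyl-4-methylidene-1,4,4a,5,6,7,8,8a-octahydronaphthalen-1-ol
Product: 8 (1S,4aR,7S,8aS)-3,4a,8,8-tetramethyl-4-methylidene-1,4,4a,5,6,7,8,8a-octahydronaphthalene-1,7-diol (axial C3 hydroxyl in drimane numbering)
Conditions: LiBHEt3 (3 equiv), THF, 0 to 40 °C; then H2O
Reagents that add atoms: none
Why: SN2 hydride opening of the epoxide at C2, the non-neopentylic carbon, by the strongly nucleophilic triethylborohydride; attack at C2 anti to the oxygen is the trans-diaxial mode and leaves the oxygen on C3 axial and cis to H-5, which is the (3S) carbinol of the target, and a borohydride does not add to the dienyl alcohol.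

Step 7
Reactants: 8 (1S,4aR,7S,8aS)-3,4a,8,8-tetramethyl-4-methylidene-1,4,4a,5,6,7,8,8a-octahydronaphthalene-1,7-diol
Product: 10 (1S,4R,4aS,7S,8aS)-4-(hydroxymethyl)-3,4a,8,8-tetramethyl-1,4,4a,5,6,7,8,8a-octahydronaphthalene-1,7-diol, via C11-boryl bis(borinate) adduct 9 (not isolated)
Conditions: 9-BBN (4 equiv), THF, 0 to 23 °C; then NaOH, H2O2, 0 °C
Reagents that add atoms: 9-borabicyclo[3.3.1]nonane (9-BBN), B1C2CCCC1CCC2 (boron and its bicyclic residue in 9); hydrogen peroxide, OO (oxygen of the C11 hydroxyl in 10)
Why: Hydroboration–oxidation; 9-BBN adds to the 1,1-disubstituted C9=C11 terminus of the diene (boron at C11) much faster than to the trisubstituted C7=C8 bond and delivers hydrogen to C9 from the face opposite the adjacent axial C10 methyl, so C11 ends cis to that methyl (9R in the target), while the two hydroxyls are carried as borinates and released in the oxidative work-up.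

Step 8
Reactants: 10 (1S,4R,4aS,7S,8aS)-4-(hydroxymethyl)-3,4a,8,8-tetramethyl-1,4,4a,5,6,7,8,8a-octahydronaphthalene-1,7-diol; 11 umbelliferone (7-hydroxy-2H-chromen-2-one)
Product: 12 7-{[(1R,4S,4aS,6S,8aS)-4,6-dihydroxy-2,5,5,8a-tetramethyl-1,4,4a,5,6,7,8,8a-octahydronaphthalen-1-yl]methoxy}-2H-chromen-2-one
Conditions: PPh3, DIAD, THF, 0 to 23 °C
Reagents that add atoms: none
Why: Mitsunobu etherification with an acidic phenol (pKa about 8); only the primary C11 hydroxyl should be activated at a useful rate, because the axial neopentylic C3–OH and the axial C6–OH flanked by two syn-axial methyl groups are too hindered; the conditions are neutral and no stereocentre is touched.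

Step 9
Reactants: 12 7-{[(1R,4S,4aS,6S,8aS)-4,6-dihydroxy-2,5,5,8a-tetramethyl-1,4,4a,5,6,7,8,8a-octahydronaphthalen-1-yl]methoxy}-2H-chromen-2-one
Product: 13 ferocaulidin, 7-{[(1R,4aS,6S,8aS)-6-hydroxy-2,5,5,8a-tetramethyl-4-oxo-1,4,4a,5,6,7,8,8a-octahydronaphthalen-1-yl]methoxy}-2H-chromen-2-one
Conditions: MnO2 (activated, large excess), CH2Cl2, 23 °C
Reagents that add atoms: none
Why: Chemoselective MnO2 oxidation of the allylic C6 alcohol to the enone, leaving the saturated C3 carbinol alone; the neutral heterogeneous conditions should avoid epimerisation at C5 and vinylogous β-elimination of the aryloxide, and C3, C5, C9 and C10 are unchanged.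

## Compound list

1 | 2,6-dimethyl-1,4-benzoquinone | CC1=CC(=O)C=C(C)C1=O | starting material
2 | 4-methylpenta-1,3-diene | CC(C)=CC=C | starting material
3 | (4aS,8aR)-2,5,5,8a-tetramethyl-4a,5,8,8a-tetrahydronaphthalene-1,4-dione | CC1=CC(=O)[C@H]2C(C)(C)C=CC[C@@]2(C)C1=O | intermediate
4 | (4aR,8aR)-2,5,5,8a-tetramethyl-4a,5,8,8a-tetrahydronaphthalene-1,4-dione | CC1=CC(=O)[C@@H]2C(C)(C)C=CC[C@@]2(C)C1=O | intermediate
5 | (4aR,6R,7S,8aR)-6,7-epoxy-2,5,5,8a-tetramethyl-4a,5,6,7,8,8a-hexahydronaphthalene-1,4-dione | CC1=CC(=O)[C@@H]2C(C)(C)[C@H]3O[C@H]3C[C@@]2(C)C1=O | intermediate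
6 | (4S,4aR,6R,7S,8aR)-6,7-epoxy-4-hydroxy-2,5,5,8a-tetramethyl-4a,5,6,7,8,8a-hexahydronaphthalen-1(4H)-one | CC1=C[C@H](O)[C@@H]2C(C)(C)[C@H]3O[C@H]3C[C@@]2(C)C1=O | intermediate
7 | (1S,4aR,6S,7R,8aS)-6,7-epoxy-3,4a,8,8-tetramethyl-4-methylidene-1,4,4a,5,6,7,8,8a-octahydronaphthalen-1-ol | CC1=C[C@H](O)[C@@H]2C(C)(C)[C@H]3O[C@H]3C[C@@]2(C)C1=C | intermediate
8 | (1S,4aR,7S,8aS)-3,4a,8,8-tetramethyl-4-methylidene-1,4,4a,5,6,7,8,8a-octahydronaphthalene-1,7-diol | CC1=C[C@H](O)[C@@H]2C(C)(C)[C@@H](O)CC[C@@]2(C)C1=C | intermediate
9 | hydroboration adduct of 8: C11 bonded to the boron of 9-BBN, both hydroxyls as 9-BBN borinates | CC1=C[C@H](OB3C4CCCC3CCC4)[C@@H]2C(C)(C)[C@@H](OB3C4CCCC3CCC4)CC[C@@]2(C)[C@@H]1CB3C4CCCC3CCC4 | intermediate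
10 | (1S,4R,4aS,7S,8aS)-4-(hydroxymethyl)-3,4a,8,8-tetramethyl-1,4,4a,5,6,7,8,8a-octahydronaphthalene-1,7-diol | CC1=C[C@H](O)[C@@H]2C(C)(C)[C@@H](O)CC[C@@]2(C)[C@@H]1CO | intermediate
11 | umbelliferone (7-hydroxy-2H-chromen-2-one) | Oc1ccc2ccc(=O)oc2c1 | starting material
12 | 7-{[(1R,4S,4aS,6S,8aS)-4,6-dihydroxy-2,5,5,8a-tetramethyl-1,4,4a,5,6,7,8,8a-octahydronaphthalen-1-yl]methoxy}-2H-chromen-2-one | CC1=C[C@H](O)[C@@H]2C(C)(C)[C@@H](O)CC[C@@]2(C)[C@@H]1COc1ccc2ccc(=O)oc2c1 | intermediate
13 | ferocaulidin, 7-{[(1R,4aS,6S,8aS)-6-hydroxy-2,5,5,8a-tetramethyl-4-oxo-1,4,4a,5,6,7,8,8a-octahydronaphthalen-1-yl]methoxy}-2H-chromen-2-one | CC1=CC(=O)[C@@H]2C(C)(C)[C@@H](O)CC[C@@]2(C)[C@@H]1COc1ccc2ccc(=O)oc2c1 | target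

## Step count and least certain steps

Total step count: 9. Longest linear sequence: 9 steps (1 and 2 to 13; 11 is commercial). No protecting group is used.

Step 1 (key step). Most likely to go wrong: slow cycloaddition, because the cis-methyl group of the diene disfavours the s-cis conformation; acid-induced oligomerisation or ene-type consumption of the diene; insufficient or reversed facial discrimination by the catalyst. Fallback: setting out from 1 and 2, the cycloaddition is run with stoichiometric BF3·OEt2 in CH2Cl2, which should give the same regiochemistry as a racemate, that is 3 together with the enantiomeric cis-adduct F1. Epimerisation as in step 2 gives 4 together with the enantiomeric trans-ene-dione F2, and the enantiomers are separated by preparative chromatography on a chiral stationary phase. The route is rejoined at 4.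

Step 2. Most likely to go wrong: incomplete epimerisation if the cis/trans equilibrium is not clearly on the trans side, and air oxidation of the dienolate. Fallback, kinetic instead of thermodynamic control: setting out from 3, deprotonation at C5 with LiN(iPr)2 and trapping with Me3SiCl (THF, −78 °C) gives the trimethylsilyl dienol ether F3. Protonolysis with Bu4NF/AcOH at −78 °C should put the proton on C5 from the face opposite the angular methyl. The route is rejoined at 4.

Step 4. Most likely to go wrong: loss of site selectivity (reduction at C9 or at both carbonyls) or conjugate reduction of the ene-dione. Fallback: setting out from 5, both carbonyls are reduced with excess NaBH4/CeCl3 to the C6,C9-diol F4. MnO2 then re-oxidises the pseudo-equatorial C9 alcohol, whose axial C–H bond is aligned with the π system, ahead of the pseudo-axial and more hindered C6 alcohol. The route is rejoined at 6.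

Step 5. Most likely to go wrong: no carbonyl addition for steric reasons, base-induced isomerisation of the γ-hydroxy enone, or attack of the ylide on the epoxide at the temperature needed. Fallback, Peterson olefination: setting out from 6, Me3SiCH2Li/CeCl3 (THF, −78 °C) adds to C9 from the face opposite the angular methyl to give the β-hydroxysilane F5. KH in THF then induces syn-elimination. The route is rejoined at 7.

Step 6. Most likely to go wrong: sluggish hydride delivery, because the axial trajectory to C2 runs between the two syn-axial methyl groups on C4 and C10, with competing attack at C3 or no opening. Fallback: setting out from 7, the epoxide is opened in the trans-diaxial sense with the softer and more nucleophilic PhSeNa (from (PhSe)2 and NaBH4, EtOH) to give the 2-phenylselanyl alcohol F6. The selenium is then removed with Bu3SnH/AIBN in toluene at 80 °C. The route is rejoined at 8.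

Step 9. Most likely to go wrong: slow oxidation, because the C6 hydroxyl is pseudo-axial (its C–H bond is poorly aligned with the π system) and hindered; on forcing, oxidation at C3 or elimination on the oxide surface. Fallback, protect, oxidise, deprotect: setting out from 12, the more accessible C3 hydroxyl is silylated with Et3SiCl/imidazole to give the 3-O-triethylsilyl ether F7. Dess–Martin periodinane then oxidises the only free hydroxyl to give the silylated ketone F8, and HF·pyridine removes the silyl group. The route is rejoined at 13.

## Further compounds

F1 | step 1 | (4aR,8aS)-2,5,5,8a-tetramethyl-4a,5,8,8a-tetrahydronaphthalene-1,4-dione (enantiomer of 3) | CC1=CC(=O)[C@@H]2C(C)(C)C=CC[C@]2(C)C1=O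
F2 | step 1 | (4aS,8aS)-2,5,5,8a-tetramethyl-4a,5,8,8a-tetrahydronaphthalene-1,4-dione (enantiomer of 4) | CC1=CC(=O)[C@H]2C(C)(C)C=CC[C@]2(C)C1=O
F3 | step 2 | (8aR)-2,5,5,8a-tetramethyl-4-(trimethylsilyloxy)-8,8a-dihydronaphthalen-1(5H)-one | CC1=CC(O[Si](C)(C)C)=C2C(C)(C)C=CC[C@@]2(C)C1=O
F4 | step 4 | (1R,4S,4aR,6R,7S,8aR)-6,7-epoxy-2,5,5,8a-tetramethyl-1,4,4a,5,6,7,8,8a-octahydronaphthalene-1,4-diol | CC1=C[C@H](O)[C@@H]2C(C)(C)[C@H]3O[C@H]3C[C@@]2(C)[C@@H]1O
F5 | step 5 | (1R,4S,4aR,6R,7S,8aR)-6,7-epoxy-2,5,5,8a-tetramethyl-1-[(trimethylsilyl)methyl]-1,4,4a,5,6,7,8,8a-octahydronaphthalene-1,4-diol | CC1=C[C@H](O)[C@@H]2C(C)(C)[C@H]3O[C@H]3C[C@@]2(C)[C@@]1(O)C[Si](C)(C)C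
F6 | step 6 | 2-(phenylselanyl) derivative of 8 (selenium axial on drimane C2, trans to the C3 hydroxyl) | CC1=C[C@H](O)[C@@H]2C(C)(C)[C@@H](O)[C@H]([Se]c3ccccc3)C[C@@]2(C)C1=C
F7 | step 9 | 3-O-triethylsilyl ether of 12 | CC1=C[C@H](O)[C@@H]2C(C)(C)[C@@H](O[Si](CC)(CC)CC)CC[C@@]2(C)[C@@H]1COc1ccc2ccc(=O)oc2c1
F8 | step 9 | 3-O-triethylsilyl ether of 13 | CC1=CC(=O)[C@@H]2C(C)(C)[C@@H](O[Si](CC)(CC)CC)CC[C@@]2(C)[C@@H]1COc1ccc2ccc(=O)oc2c1
A1 | alternative 1 | (2E,6E)-9-[(2R)-3,3-dimethyloxiran-2-yl]-3,7-dimethylnona-2,6-dien-1-yl acetate [(10R)-10,11-epoxyfarnesyl acetate] | CC(=O)OC/C=C(\C)CC/C=C(\C)CC[C@H]1OC1(C)C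
A2 | alternative 1 | [(1R,4aS,6R,8aR)-6-hydroxy-2,5,5,8a-tetramethyl-1,4,4a,5,6,7,8,8a-octahydronaphthalen-1-yl]methyl acetate (equatorial C3 hydroxyl) | CC1=CC[C@@H]2C(C)(C)[C@H](O)CC[C@@]2(C)[C@@H]1COC(C)=O
A3 | alternative 2 | 2-methyl-2-(3-oxobutyl)cyclohexane-1,3-dione | CC(=O)CCC1(C)C(=O)CCCC1=O
A4 | alternative 2 | (R)-Wieland–Miescher ketone, (8aR)-8a-methyl-3,4,8,8a-tetrahydronaphthalene-1,6(2H,7H)-dione | C[C@@]12CCC(=O)C=C1CCCC2=O
A5 | alternative 3 | methyl (2E,6S,8Z,10E)-6-[(tert-butyldimethylsilyl)oxy]-3,7,7-trimethyl-9-[(trimethylsilyl)oxy]dodeca-2,8,10-trienoate | COC(=O)/C=C(\C)CC[C@H](O[Si](C)(C)C(C)(C)C)C(C)(C)/C=C(O[Si](C)(C)C)/C=C/C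
A6 | alternative 3 | trans-fused cycloadduct of A5: methyl ester on C9 and methyl on C8 cis to the angular methyl, trimethylsilyl enol ether at C6=C7, tert-butyldimethylsilyl ether at C3 (drimane numbering) | C[C@@H]1C=C(O[Si](C)(C)C)[C@@H]2C(C)(C)[C@@H](O[Si](C)(C)C(C)(C)C)CC[C@@]2(C)[C@@H]1C(=O)OC
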